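## Retrosynthetic overview

1. C1=C2 (E)-chloroalkene ⇐ terminal alkyne by hydrozirconation–chlorination; C3–C4 ⇐ C4 aldehyde + allenyl boronate under chiral phosphoric acid catalysis (sets C4).
2. C10–C11 bond, the C10 stereocentre and the (Z)-chloromethylidene ⇐ C10 aldehyde + racemic 2-benzyl-1-chloroallyl boronate in one new chiral-phosphoric-acid-catalysed α-chloroallylboration (key step).
3. C10 aldehyde ⇐ hydroformylation of a C8=C9 alkene ⇐ Wittig methylenation of a C8 aldehyde.
4. C5/C7 syn-dimethyl unit ⇐ organocatalytic methanolysis of meso-2,4-dimethylglutaric anhydride (first stereocentres).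
5. The target is acyclic, so no ring is formed; order of events: C5/C7 → C10 with the Z-alkene → C4 → E-alkene.

Assumption: the route is written for the cinchona catalyst that opens 1 to the (2S,4R) acid-ester 2, and (R)-TRIP is taken to deliver allyl/allenyl boronates to the Re face of an aldehyde; if the TRIP sense is opposite, (R)-TRIP is used with no other change. Atom labels in the text follow the target: C1 = ClCH= of the E-alkene, C4 and C10 = acetoxy carbons, C5 and C7 = methyl carbons, C13 = PhCH2, C14 = the =CHCl carbon on C12. (S)-TRIP = (S)-3,3′-bis(2,4,6-triisopropylphenyl)-1,1′-binaphthyl-2,2′-diyl hydrogen phosphate.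

## Route

Step 1
Reactants: 1 meso-2,4-dimethylglutaric anhydride (cis-3,5-dimethyloxane-2,6-dione)
Product: 2 (2S,4R)-5-methoxy-2,4-dimethyl-5-oxopentanoic acid
Conditions: (DHQ)2AQN or (DHQD)2AQN (10–30 mol %, the pseudoenantiomer that gives 2S,4R), MeOH (10 equiv), Et2O, −40 °C
Reagents that add atoms: methanol (CO)
Why: Cinchona-alkaloid (general-base) catalysed alcoholytic desymmetrisation of a meso anhydride; the catalyst delivers methanol to one enantiotopic carbonyl, so both methyl stereocentres (C5 and C7) are set in one operation from an achiral compound.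

Step 2
Reactants: 2
Product: 3 methyl (2R,4S)-5-hydroxy-2,4-dimethylpentanoate
Conditions: BH3·SMe2 (1.2 equiv), THF, 0 °C to rt; MeOH quench
Reagents that add atoms: none
Why: Chemoselective borane reduction of the free acid (through the acyloxyborane) leaves the methyl ester untouched; 3 is used at once so the δ-hydroxy ester does not lactonise.

Step 3
Reactants: 3
Product: 4 methyl (2R,4S)-2,4-dimethyl-5-oxopentanoate
Conditions: TEMPO (10 mol %), PhI(OAc)2 (1.1 equiv), CH2Cl2, rt
Reagents that add atoms: none
Why: Oxoammonium (TEMPO) oxidation of the primary alcohol is non-basic, so the α-stereocentre (C7) is not epimerised and the ester is inert.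

Step 4
Reactants: 4
Product: 5 methyl (2R,4S)-2,4-dimethylhex-5-enoate
Conditions: Ph3PCH3Br (1.3 equiv), KN(SiMe3)2 (1.25 equiv), THF, 0 °C; then 4, −78 °C to 0 °C
Reagents that add atoms: methyltriphenylphosphonium bromide (C[P+](c1ccccc1)(c1ccccc1)c1ccccc1.[Br-])
Why: Wittig methylenation with the salt-free non-stabilised ylide is fast at low temperature, which keeps the α-methyl aldehyde configurationally intact; the ester does not react.

Step 5
Reactants: 5
Product: 6 methyl (2R,4R)-2,4-dimethyl-7-oxoheptanoate
Conditions: Rh(acac)(CO)2 (1 mol %), Xantphos (4 mol %), CO/H2 (1:1, 20 bar), toluene, 70 °C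
Reagents that add atoms: carbon monoxide ([C-]#[O+])
Why: Linear-selective rhodium hydroformylation with a wide-bite-angle diphosphine adds C10 as the aldehyde; the branch at C7 further blocks the iso-aldehyde, and C7 is γ to the new carbonyl and not epimerisable.

Step 6
Reactants: 7 2-bromo-3-phenylprop-1-ene; 8 2-(dichloromethyl)-4,4,5,5-tetramethyl-1,3,2-dioxaborolane
Product: 11 racemic 2-(2-benzyl-1-chloroprop-2-en-1-yl)-4,4,5,5-tetramethyl-1,3,2-dioxaborolane, via alkenylmagnesium bromide 9 (not isolated), via magnesium boronate complex 10 (not isolated)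
Conditions: Mg, THF, rt; then 8, THF, −78 °C to rt
Reagents that add atoms: none
Why: Matteson-type 1,2-metallate rearrangement; the alkenyl Grignard adds to boron and the alkenyl group migrates to carbon with loss of one chloride, giving the α-chloroallyl pinacol boronate, which does not undergo 1,3-boron shift at rt.

Step 7
Reactants: 6; 11 (racemic, 2.5 equiv)
Product: 12 methyl (2R,4R,7R,9Z)-9-benzyl-10-chloro-7-hydroxy-2,4-dimethyldec-9-enoate
Conditions: (S)-TRIP (10 mol %), 4 Å molecular sieves, toluene, −30 °C; aq. NaHCO3 work-up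
Reagents that add atoms: none
Why: Proposed new method: a chiral-phosphoric-acid-catalysed, reagent-resolving α-chloroallylboration. The boronate adds through the usual closed six-membered chair with the aldehyde chain equatorial; the acid hydrogen-bonds to a pinacol oxygen while its phosphoryl oxygen holds the formyl C–H, and with (S)-TRIP this exposes the Si face of 6, making C10 R. In that chair the α-chlorine prefers the axial site (away from the pinacol methyls, free of allylic 1,2-strain with the 2-benzyl group, favoured by dipole and σ*C–Cl effects), which places Cl cis to C11 in the new C12=C14 bond, i.e. Z. Only (R)-11 can put chlorine axial in the Si-face chair, so it reacts fast; (S)-11 would need equatorial chlorine or the blocked Re face and is left behind, hence the excess of racemate. The uncatalysed background is slow at −30 °C for this hindered, electron-poor boronate. Closest known reactions: the thermal Z-selective α-chloroallylboration of aldehydes with chirality transfer from enantioenriched reagents (Hoffmann type), and TRIP-catalysed allylboration including kinetically resolving additions of racemic α-substituted allyl boronates; an α-chloro, 2-substituted boronate has not been used in this way.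

Step 8
Reactants: 12
Product: 13 (2R,4R,7R,9Z)-9-benzyl-10-chloro-7-hydroxy-2,4-dimethyldec-9-enal
Conditions: i-Bu2AlH (2.2 equiv), CH2Cl2, −78 °C; MeOH, then aq. potassium sodium tartrate
Reagents that add atoms: none
Why: Partial ester reduction; the first equivalent is consumed by the hydroxyl and the second gives a tetrahedral aluminium hemiacetal that is stable at −78 °C and releases the aldehyde only on work-up; the chloroalkene is inert, and 13 is used crude and cold to protect C5.

Step 9
Reactants: 13
Product: 14 (1Z,4R,7R,9R,10S)-2-benzyl-1-chloro-7,9-dimethyltridec-1-en-12-yne-4,10-diol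
Conditions: allenylboronic acid pinacol ester (1.5 equiv), (S)-TRIP (10 mol %), 4 Å molecular sieves, toluene, −20 °C
Reagents that add atoms: allenylboronic acid pinacol ester (C=C=CB1OC(C)(C)C(C)(C)O1)
Why: Chiral-phosphoric-acid-catalysed propargylation (SE2′ through a six-membered chair); (S)-TRIP directs Si-face attack and gives the (S) carbinol at C4, anti to the C5 methyl, overriding the small Felkin preference of this α-methyl aldehyde; the remote secondary hydroxyl does not exchange with the pinacol boronate.

Step 10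
Reactants: 14
Product: 15 (1Z,4R,7R,9R,10S)-2-benzyl-1-chloro-7,9-dimethyltridec-1-en-12-yne-4,10-diyl diacetate
Conditions: Ac2O (3 equiv), pyridine, DMAP (5 mol %), CH2Cl2, 0 °C to rt
Reagents that add atoms: acetic anhydride (CC(=O)OC(C)=O)
Why: DMAP-catalysed acylation of both secondary alcohols in one operation; no stereocentre is touched.

Step 11
Reactants: 15
Product: 17 (1Z,4R,7R,9R,10S,12E)-2-benzyl-1,13-dichloro-7,9-dimethyltrideca-1,12-diene-4,10-diyl diacetate, via alkenylzirconocene chloride 16 (not isolated)
Conditions: Cp2Zr(H)Cl (1.5 equiv), THF, 0 °C to rt, 30 min; then NCS (1.6 equiv), 0 °C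
Reagents that add atoms: N-chlorosuccinimide (O=C1CCC(=O)N1Cl)
Why: Hydrozirconation–halogenation; syn addition of Zr–H puts zirconium on the terminal carbon and chlorination with retention gives the E-chloroalkene, while the acetates and the trisubstituted chloroalkene react far more slowly than the terminal alkyne.

## Compound list

1 | meso-2,4-dimethylglutaric anhydride (cis-3,5-dimethyloxane-2,6-dione) | O=C1[C@@H](C)C[C@@H](C)C(=O)O1 | starting material
2 | (2S,4R)-5-methoxy-2,4-dimethyl-5-oxopentanoic acid | OC(=O)[C@@H](C)C[C@@H](C)C(=O)OC | intermediate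
3 | methyl (2R,4S)-5-hydroxy-2,4-dimethylpentanoate | OC[C@@H](C)C[C@@H](C)C(=O)OC | intermediate
4 | methyl (2R,4S)-2,4-dimethyl-5-oxopentanoate | O=C[C@@H](C)C[C@@H](C)C(=O)OC | intermediate
5 | methyl (2R,4S)-2,4-dimethylhex-5-enoate | C=C[C@@H](C)C[C@@H](C)C(=O)OC | intermediate
6 | methyl (2R,4R)-2,4-dimethyl-7-oxoheptanoate | O=CCC[C@@H](C)C[C@@H](C)C(=O)OC | intermediate
7 | 2-bromo-3-phenylprop-1-ene | C=C(Br)Cc1ccccc1 | starting material
8 | 2-(dichloromethyl)-4,4,5,5-tetramethyl-1,3,2-dioxaborolane | ClC(Cl)B1OC(C)(C)C(C)(C)O1 | starting material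
9 | (3-phenylprop-1-en-2-yl)magnesium bromide | C=C([Mg]Br)Cc1ccccc1 | intermediate
10 | bromomagnesium (dichloromethyl)(3-phenylprop-1-en-2-yl)(pinacolato)borate | C=C(Cc1ccccc1)[B-]1(C(Cl)Cl)OC(C)(C)C(C)(C)O1.[Mg+]Br | intermediate
11 | racemic 2-(2-benzyl-1-chloroprop-2-en-1-yl)-4,4,5,5-tetramethyl-1,3,2-dioxaborolane | C=C(Cc1ccccc1)C(Cl)B1OC(C)(C)C(C)(C)O1 | intermediate
12 | methyl (2R,4R,7R,9Z)-9-benzyl-10-chloro-7-hydroxy-2,4-dimethyldec-9-enoate | O[C@H](CC[C@@H](C)C[C@@H](C)C(=O)OC)C/C(=C\Cl)Cc1ccccc1 | intermediate
13 | (2R,4R,7R,9Z)-9-benzyl-10-chloro-7-hydroxy-2,4-dimethyldec-9-enal | O[C@H](CC[C@@H](C)C[C@@H](C)C=O)C/C(=C\Cl)Cc1ccccc1 | intermediate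
14 | (1Z,4R,7R,9R,10S)-2-benzyl-1-chloro-7,9-dimethyltridec-1-en-12-yne-4,10-diol | O[C@H](CC[C@@H](C)C[C@@H](C)[C@H](CC#C)O)C/C(=C\Cl)Cc1ccccc1 | intermediate
15 | (1Z,4R,7R,9R,10S)-2-benzyl-1-chloro-7,9-dimethyltridec-1-en-12-yne-4,10-diyl diacetate | CC(=O)O[C@H](CC[C@@H](C)C[C@@H](C)[C@H](CC#C)OC(C)=O)C/C(=C\Cl)Cc1ccccc1 | intermediate
16 | (E)-alkenylzirconocene chloride of 15 (Cp2Zr(Cl) on the terminal alkene carbon C1) | CC(=O)O[C@H](CC[C@@H](C)C[C@@H](C)[C@H](C/C=C/[Zr](Cl)(C1C=CC=C1)C1C=CC=C1)OC(C)=O)C/C(=C\Cl)Cc1ccccc1 | intermediate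
17 | (1Z,4R,7R,9R,10S,12E)-2-benzyl-1,13-dichloro-7,9-dimethyltrideca-1,12-diene-4,10-diyl diacetate (CNP0493673.1) | CC(=O)O[C@H](CC[C@@H](C)C[C@@H](C)[C@H](C/C=C/Cl)OC(C)=O)C/C(=C\Cl)Cc1ccccc1 | target

## Step count and risks

Total steps: 11. Longest linear sequence: 10 (steps 1–5 and 7–11); step 6 is a one-step side branch.

Most likely to fail, in this order:

**Step 7 (the new reaction).** Risks are low conversion, incomplete reagent resolution (C10 epimers) or E/Z leakage. The fallback uses known chemistry and puts the chirality into the reagent instead of the catalyst. Diisopropyl (dichloromethyl)boronate is transesterified with (S,S)-1,2-dicyclohexylethane-1,2-diol to (4S,5S)-4,5-dicyclohexyl-2-(dichloromethyl)-1,3,2-dioxaborolane F1. Grignard reagent 9 is added at −78 °C and the ZnCl2-promoted, diol-controlled 1,2-migration (Matteson homologation) gives (4S,5S)-2-[(1R)-2-benzyl-1-chloroprop-2-en-1-yl]-4,5-dicyclohexyl-1,3,2-dioxaborolane F2. F2 and 6, without catalyst in toluene at rt, react through the same chair with axial chlorine (Hoffmann-type chirality transfer) to give the (10R,Z) product. This fallback sets out from 6 (with 9) and comes back at 12.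

**Step 9.** The catalyst must override the Felkin preference of the α-methyl aldehyde, allenyl transfer is the less selective member of this catalyst family for aliphatic aldehydes, and a free hydroxyl is present. The fallback changes the C3 unit and the way the E-chloroalkene is made. Aldehyde 13 is allylated with allylboronic acid pinacol ester and (S)-TRIP, the best-precedented and most face-selective variant, to give (1Z,4R,7R,9R,10S)-2-benzyl-1-chloro-7,9-dimethyltrideca-1,12-diene-4,10-diol F4. Ac2O/pyridine/DMAP gives (1Z,4R,7R,9R,10S)-2-benzyl-1-chloro-7,9-dimethyltrideca-1,12-diene-4,10-diyl diacetate F5. Kinetically E-selective cross-metathesis of the terminal alkene with (E)-1,2-dichloroethene, using the molybdenum monoaryloxide pyrrolide alkylidene Mo(NC6F5)(CHCMe2Ph)(2,5-Me2C4H2N)(OAr) with Ar = 2,6-(2,4,6-iPr3C6H2)2C6H3, installs the E-chloroalkene; the trisubstituted chloroalkene does not take part. This fallback sets out from 13 and comes back at 17.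

**Step 8.** Partial reduction of a hydroxy ester may over-reduce or stall. The fallback is a two-stage redox. LiAlH4 in THF at 0 °C reduces 12 fully to (2R,4R,7R,9Z)-9-benzyl-10-chloro-2,4-dimethyldec-9-ene-1,7-diol F3. TEMPO (cat.)/PhI(OAc)2 in CH2Cl2 then oxidises only the primary alcohol. This fallback sets out from 12 and comes back at 13.

## Further compounds

F1 | step 7 | (4S,5S)-4,5-dicyclohexyl-2-(dichloromethyl)-1,3,2-dioxaborolane | ClC(Cl)B1O[C@@H](C2CCCCC2)[C@H](C2CCCCC2)O1
F2 | step 7 | (4S,5S)-2-[(1R)-2-benzyl-1-chloroprop-2-en-1-yl]-4,5-dicyclohexyl-1,3,2-dioxaborolane | C=C(Cc1ccccc1)[C@H](Cl)B1O[C@@H](C2CCCCC2)[C@H](C2CCCCC2)O1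
F3 | step 8 | (2R,4R,7R,9Z)-9-benzyl-10-chloro-2,4-dimethyldec-9-ene-1,7-diol | O[C@H](CC[C@@H](C)C[C@@H](C)CO)C/C(=C\Cl)Cc1ccccc1
F4 | step 9 | (1Z,4R,7R,9R,10S)-2-benzyl-1-chloro-7,9-dimethyltrideca-1,12-diene-4,10-diol | O[C@H](CC[C@@H](C)C[C@@H](C)[C@H](CC=C)O)C/C(=C\Cl)Cc1ccccc1
F5 | step 9 | (1Z,4R,7R,9R,10S)-2-benzyl-1-chloro-7,9-dimethyltrideca-1,12-diene-4,10-diyl diacetate | CC(=O)O[C@H](CC[C@@H](C)C[C@@H](C)[C@H](CC=C)OC(C)=O)C/C(=C\Cl)Cc1ccccc1
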